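The route rests on tracing the ketal C–O bond to the ring OCH carbon (C4–Oa, Oa on C9) back to an ester and the adjacent ring bond C4=C5 to a carbonyl–olefin metathesis. In one operation a titanium alkylidene joins the ester carbon C4 to the allyl carbon C5 and closes the oxepene C4–C5–C6–C7–C8–C9–Oa, so the two halves are united by acylation alone. The precursor is the C9 ester of a 2-methylidene-3-silyloxy-4-arylbutanoic acid with an allyl group and a silyl ether on C7. The feature exploited is the seven-membered ring hidden in the 2,8-dioxabicyclo[3.2.1]octane: once it exists, the C7 oxygen (Ob) adds across it to C4.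

Key step: step 10

Atom labels: C1 = ArCH2, C2 = CHOAc, C3 = carbinol carbon, C3′ = its CH2OAc, C4 = ketal carbon, C5/C6 = ring CH2CH2, C7 = CMe, C8 = ring CH2, C9 = ring OCH, Oa = oxygen on C9, Ob = oxygen on C7, C10=C11 = first alkene; the target is (2R,3S,4R,7R,9S,10E).

Assumption: C4 needs no control of its own, because the bridgeheads C4 and C7 of the bicyclo[3.2.1] ketal can only be joined on one face; the (S)-BINOL/Ti(OiPr)4 catalyst and β-isocupreidine are taken to show their usual facial preference with these substrates.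

Design remarks: the C7 hydroxyl is silylated only after the ester union, since a tertiary hydroxyl cannot be silylated in preference to the secondary C9 hydroxyl of the diol. After the key step both silyl ethers are removed with fluoride before acid is added, so that the C7 hydroxyl is the only nucleophile present when the alkoxydiene is protonated.

Step 1
Reactants: 1 2,5-dimethoxy-4-methylbenzaldehyde
Product: 3 (2,5-dimethoxy-4-methylphenyl)acetaldehyde, via aryl enol ether 2 (not isolated)
Conditions: Ph3P(CH2OMe)Cl, KOtBu, THF, 0 → 23 °C; then 2 M HCl, 40 °C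
Reagents that add atoms: (methoxymethyl)triphenylphosphonium chloride, COC[P+](c1ccccc1)(c1ccccc1)c1ccccc1.[Cl-]; water, O
Why: Wittig methoxymethylenation followed by acid hydrolysis of the electron-rich aryl enol ether is the standard one-carbon homologation of a benzaldehyde to an arylacetaldehyde, and the crude aldehyde should be used at once because it self-condenses on storage.

Step 2
Reactants: 3 (2,5-dimethoxy-4-methylphenyl)acetaldehyde; 4 1,1,1,3,3,3-hexafluoropropan-2-yl acrylate
Product: 5 hexafluoroisopropyl (3R)-4-(2,5-dimethoxy-4-methylphenyl)-3-hydroxy-2-methylidenebutanoate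
Conditions: β-isocupreidine (10 mol %), DMF, −55 °C
Reagents that add atoms: none
Why: Asymmetric Morita–Baylis–Hillman reaction, in which the quinuclidine nitrogen of the catalyst adds to the activated acrylate and its phenol hydrogen-bonds the aldolate, a combination that gives (R)-carbinols with aliphatic aldehydes and should therefore set C2 as R.

Step 3
Reactants: 5 hexafluoroisopropyl (3R)-4-(2,5-dimethoxy-4-methylphenyl)-3-hydroxy-2-methylidenebutanoate
Product: 6 hexafluoroisopropyl (3R)-3-[(tert-butyldimethylsilyl)oxy]-4-(2,5-dimethoxy-4-methylphenyl)-2-methylidenebutanoate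
Conditions: TBSOTf, 2,6-lutidine, CH2Cl2, −78 → 0 °C
Reagents that add atoms: tert-butyldimethylsilyl triflate, CC(C)(C)[Si](C)(C)OS(=O)(=O)C(F)(F)F
Why: Silylation of the secondary allylic alcohol with the silyl triflate and a non-nucleophilic base should leave the activated ester untouched.

Step 4
Reactants: 6 hexafluoroisopropyl (3R)-3-[(tert-butyldimethylsilyl)oxy]-4-(2,5-dimethoxy-4-methylphenyl)-2-methylidenebutanoate
Product: 7 (3R)-3-[(tert-butyldimethylsilyl)oxy]-4-(2,5-dimethoxy-4-methylphenyl)-2-methylidenebutanoic acid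
Conditions: LiOH, THF/H2O, 0 °C; then 1 M HCl to pH 4
Reagents that add atoms: lithium hydroxide, [Li+].[OH-]
Why: Saponification of the electron-poor hexafluoroisopropyl ester should be much faster at 0 °C than cleavage of the silyl ether, and C2 cannot epimerise because its hydrogen is not acidic.

Step 5
Reactants: 8 geranial; 9 allyltributylstannane
Product: 10 (4S,5E)-6,10-dimethylundeca-1,5,9-trien-4-ol
Conditions: Ti(OiPr)4 (10 mol %), (S)-BINOL (20 mol %), 4 Å MS, CH2Cl2, −20 °C
Reagents that add atoms: none
Why: Keck asymmetric allylation, in which the BINOL–titanium Lewis acid activates the enal for 1,2-addition and the (S)-ligand directs allyl to the face that gives the (S)-carbinol with α,β-unsaturated aldehydes, which sets C9.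

Step 6
Reactants: 10 (4S,5E)-6,10-dimethylundeca-1,5,9-trien-4-ol
Product: 11 (4S,5E)-4-hydroxy-6,10-dimethylundeca-5,9-dien-2-one
Conditions: PdCl2 (10 mol %), CuCl, O2 (1 atm), DMF/H2O, 23 °C
Reagents that add atoms: water, O
Why: Tsuji–Wacker oxidation, in which divalent palladium activates only the monosubstituted alkene for Markovnikov hydroxypalladation (the trisubstituted alkenes are too hindered to coordinate) and β-hydride elimination gives the methyl ketone with C9 untouched.

Step 7
Reactants: 11 (4S,5E)-4-hydroxy-6,10-dimethylundeca-5,9-dien-2-one; 12 allyl bromide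
Product: 13 (4R,6S,7E)-4,8,12-trimethyltrideca-1,7,11-triene-4,6-diol
Conditions: In powder, THF/H2O, 23 °C
Reagents that add atoms: none
Why: Barbier-type allylindium addition under Cram-chelate control, in which the free C9 hydroxyl and the ketone bind indium in a six-membered chelate with the dienyl group equatorial and allyl adds axially, which should give the 1,3-anti diol and set C7 as R (a minor syn isomer would be removed by chromatography).

Step 8
Reactants: 13 (4R,6S,7E)-4,8,12-trimethyltrideca-1,7,11-triene-4,6-diol; 7 (3R)-3-[(tert-butyldimethylsilyl)oxy]-4-(2,5-dimethoxy-4-methylphenyl)-2-methylidenebutanoic acid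
Product: 14 C9 ester of diol 13 with acid 7, C7 hydroxyl free
Conditions: 2-methyl-6-nitrobenzoic anhydride, DMAP, Et3N, CH2Cl2, 23 °C
Reagents that add atoms: none
Why: Shiina esterification through the mixed anhydride and DMAP should acylate the secondary allylic C9 hydroxyl only, the tertiary C7 hydroxyl being too hindered, so the union needs no protecting group on the diol.

Step 9
Reactants: 14 C9 ester with free C7 hydroxyl
Product: 15 C9 ester with C7 triethylsilyl ether (olefinic ester, precursor of the key step)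
Conditions: TESOTf, 2,6-lutidine, CH2Cl2, −78 → 0 °C
Reagents that add atoms: triethylsilyl triflate, CC[Si](CC)(CC)OS(=O)(=O)C(F)(F)F
Why: Silyl triflates with 2,6-lutidine silylate tertiary alcohols at low temperature, and the ester, the silyl ether at C2 and the arene should be inert.

Step 10
Reactants: 15 C9 ester with C7 triethylsilyl ether
Product: 16 seven-membered cyclic enol ether (2,3,4,5-tetrahydrooxepine with C4=C5, 2-alkoxydiene)
Conditions: TiCl4, TMEDA, Zn, PbCl2 (cat.), CH3CHBr2, THF/CH2Cl2, 0 → 65 °C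
Reagents that add atoms: none
Why: Reduction of TiCl4–TMEDA by PbCl2-activated Zn in the presence of CH3CHBr2 generates a low-valent titanium ethylidene, which exchanges by [2+2] addition and cycloreversion with the monosubstituted alkene of the C7 allyl group (propene is lost) and so places a titanium alkylidene on C5. This tethered alkylidene adds to the C4 ester carbonyl to give an oxatitanacyclobutane that cycloreverts to the C4=C5 enol ether and a titanium oxo species, so the step is a carbonyl–olefin metathesis. The closest known reaction type is the olefinic ester cyclisation with the Takai–Utimoto ethylidene reagent, which is established for six- and seven-membered cyclic enol ethers. The oxepene ring C4–C5–C6–C7–C8–C9–Oa is closed by intramolecular carbonyl olefination (ring-closing carbonyl–olefin metathesis), the ester C4–Oa bond being already in place. No stereocentre is formed: C2, C7 and C9 are spectators and the C10=C11 geometry is not touched. The step needs chemoselectivity for the terminal vinyl group over the 1,1-disubstituted C3=C3′ alkene and the two trisubstituted alkenes, which their steric shielding should secure, and 1,2-olefination of the conjugated carbonyl, which intramolecular seven-membered delivery favours over intermolecular attack on the α-branched acrylate.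

Step 11
Reactants: 16 seven-membered cyclic enol ether
Product: 18 bicyclic ketal with free C2 allylic alcohol, via desilylated diol enol ether 17 (not isolated)
Conditions: TBAF, THF, 0 → 23 °C; then PPTS (excess over TBAF), 23 °C
Reagents that add atoms: none
Why: Fluoride removes both silyl ethers without touching the base-stable alkoxydiene, and the pyridinium acid then protonates C5 so that the C7 hydroxyl adds to the C4 oxocarbenium ion across the ring (5-exo ketalisation), with C4 fixed as R by the cis-fusion of the bridgeheads and the C9 dienyl group equatorial on the dioxane chair.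

Step 12
Reactants: 18 bicyclic ketal with free C2 allylic alcohol
Product: 19 (2R,3S)-C3/C3′ epoxy alcohol
Conditions: VO(acac)2 (5 mol %), t-BuOOH, CH2Cl2, 0 → 23 °C
Reagents that add atoms: tert-butyl hydroperoxide, CC(C)(C)OO
Why: Vanadium-catalysed hydroxyl-directed epoxidation selects the allylic-alcohol alkene C3=C3′ over the isolated trisubstituted alkenes, and the transition state that avoids A(1,2) strain with the bulky C4 substituent (O–C2–C3=C3′ dihedral near 50°, C2–H next to C4) should give the erythro epoxy alcohol, which sets C3 as S.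

Step 13
Reactants: 19 (2R,3S)-C3/C3′ epoxy alcohol
Product: 20 C3′ acetate with free C2 and C3 hydroxyls
Conditions: CsOAc, AcOH, DMF, 60 °C
Reagents that add atoms: acetic acid, CC(=O)O (delivered as cesium acetate, CC(=O)[O-].[Cs+])
Why: Acetate opens the 2,2-disubstituted epoxide by SN2 attack at the unsubstituted carbon C3′, so the C3–O bond and its configuration are kept, while Payne rearrangement would require attack at the quaternary C3 and is not expected.

Step 14
Reactants: 20 C3′ acetate with free C2 and C3 hydroxyls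
Product: 21 C2,C3′ diacetate of the dimethyl ether
Conditions: Ac2O, pyridine, DMAP (cat.), CH2Cl2, 0 → 23 °C
Reagents that add atoms: acetic anhydride, CC(=O)OC(C)=O
Why: DMAP-catalysed acetylation should esterify the secondary C2 hydroxyl (and any hydroxyl bared by acetyl migration between C3′ and C2) but not the tertiary C3 hydroxyl, which is flanked by two fully substituted carbons.

Step 15
Reactants: 21 C2,C3′ diacetate of the dimethyl ether
Product: 23 CNP0160303.2, via benzoquinone 22 (not isolated)
Conditions: (NH4)2Ce(NO3)6, MeCN/H2O, 0 °C; then Na2S2O4, EtOAc/H2O, 23 °C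
Reagents that add atoms: water, O
Why: Oxidative demethylation of the 1,4-dimethoxyarene through its radical cation and addition of water gives the benzoquinone, and dithionite reduces it to the hydroquinone without affecting the esters, the ketal or the alkenes.

Compound list
1 | 2,5-dimethoxy-4-methylbenzaldehyde | COc1cc(C=O)c(OC)cc1C | starting material
2 | 1,4-dimethoxy-2-(2-methoxyethenyl)-5-methylbenzene, E/Z mixture (not isolated) | COC=Cc1cc(OC)c(C)cc1OC | intermediate
3 | 2-(2,5-dimethoxy-4-methylphenyl)acetaldehyde | O=CCc1cc(OC)c(C)cc1OC | intermediate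
4 | 1,1,1,3,3,3-hexafluoropropan-2-yl acrylate | C=CC(=O)OC(C(F)(F)F)C(F)(F)F | starting material
5 | 1,1,1,3,3,3-hexafluoropropan-2-yl (3R)-4-(2,5-dimethoxy-4-methylphenyl)-3-hydroxy-2-methylidenebutanoate | C=C([C@@H](Cc1cc(OC)c(C)cc1OC)O)C(=O)OC(C(F)(F)F)C(F)(F)F | intermediate
6 | 1,1,1,3,3,3-hexafluoropropan-2-yl (3R)-3-[(tert-butyldimethylsilyl)oxy]-4-(2,5-dimethoxy-4-methylphenyl)-2-methylidenebutanoate | C=C([C@@H](Cc1cc(OC)c(C)cc1OC)O[Si](C)(C)C(C)(C)C)C(=O)OC(C(F)(F)F)C(F)(F)F | intermediate
7 | (3R)-3-[(tert-butyldimethylsilyl)oxy]-4-(2,5-dimethoxy-4-methylphenyl)-2-methylidenebutanoic acid | C=C([C@@H](Cc1cc(OC)c(C)cc1OC)O[Si](C)(C)C(C)(C)C)C(=O)O | intermediate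
8 | geranial, (2E)-3,7-dimethylocta-2,6-dienal | O=C/C=C(\C)CCC=C(C)C | starting material
9 | allyltributylstannane | C=CC[Sn](CCCC)(CCCC)CCCC | starting material
10 | (4S,5E)-6,10-dimethylundeca-1,5,9-trien-4-ol | C=CC[C@H](O)/C=C(\C)CCC=C(C)C | intermediate
11 | (4S,5E)-4-hydroxy-6,10-dimethylundeca-5,9-dien-2-one | CC(=O)C[C@H](O)/C=C(\C)CCC=C(C)C | intermediate
12 | allyl bromide | C=CCBr | starting material
13 | (4R,6S,7E)-4,8,12-trimethyltrideca-1,7,11-triene-4,6-diol (7R,9S in the atom labels) | C=CC[C@@](C)(O)C[C@H](O)/C=C(\C)CCC=C(C)C | intermediate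
14 | (4R,6S,7E)-4-hydroxy-4,8,12-trimethyltrideca-1,7,11-trien-6-yl (3R)-3-[(tert-butyldimethylsilyl)oxy]-4-(2,5-dimethoxy-4-methylphenyl)-2-methylidenebutanoate | C=C([C@@H](Cc1cc(OC)c(C)cc1OC)O[Si](C)(C)C(C)(C)C)C(=O)O[C@@H](C[C@@](C)(CC=C)O)/C=C(\C)CCC=C(C)C | intermediate
15 | (4R,6S,7E)-4,8,12-trimethyl-4-[(triethylsilyl)oxy]trideca-1,7,11-trien-6-yl (3R)-3-[(tert-butyldimethylsilyl)oxy]-4-(2,5-dimethoxy-4-methylphenyl)-2-methylidenebutanoate | C=C([C@@H](Cc1cc(OC)c(C)cc1OC)O[Si](C)(C)C(C)(C)C)C(=O)O[C@@H](C[C@@](C)(CC=C)O[Si](CC)(CC)CC)/C=C(\C)CCC=C(C)C | intermediate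
16 | (2S,4R)-7-{(3R)-3-[(tert-butyldimethylsilyl)oxy]-4-(2,5-dimethoxy-4-methylphenyl)but-1-en-2-yl}-2-[(1E)-2,6-dimethylhepta-1,5-dien-1-yl]-4-methyl-4-[(triethylsilyl)oxy]-2,3,4,5-tetrahydrooxepine | C=C([C@@H](Cc1cc(OC)c(C)cc1OC)O[Si](C)(C)C(C)(C)C)C2=CC[C@@](C)(O[Si](CC)(CC)CC)C[C@@H](/C=C(\C)CCC=C(C)C)O2 | intermediate
17 | (2S,4R)-7-[(3R)-4-(2,5-dimethoxy-4-methylphenyl)-3-hydroxybut-1-en-2-yl]-2-[(1E)-2,6-dimethylhepta-1,5-dien-1-yl]-4-methyl-2,3,4,5-tetrahydrooxepin-4-ol (not isolated) | C=C([C@@H](Cc1cc(OC)c(C)cc1OC)O)C2=CC[C@@](C)(O)C[C@@H](/C=C(\C)CCC=C(C)C)O2 | intermediate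
18 | (2R)-1-(2,5-dimethoxy-4-methylphenyl)-3-{(1R,3S,5R)-3-[(1E)-2,6-dimethylhepta-1,5-dien-1-yl]-5-methyl-2,8-dioxabicyclo[3.2.1]octan-1-yl}but-3-en-2-ol | C=C([C@@H](Cc1cc(OC)c(C)cc1OC)O)[C@]12CC[C@](C)(C[C@@H](/C=C(\C)CCC=C(C)C)O1)O2 | intermediate
19 | (1R)-2-(2,5-dimethoxy-4-methylphenyl)-1-[(2S)-2-{(1R,3S,5R)-3-[(1E)-2,6-dimethylhepta-1,5-dien-1-yl]-5-methyl-2,8-dioxabicyclo[3.2.1]octan-1-yl}oxiran-2-yl]ethan-1-ol | C3O[C@@]3([C@@H](Cc1cc(OC)c(C)cc1OC)O)[C@]12CC[C@](C)(C[C@@H](/C=C(\C)CCC=C(C)C)O1)O2 | intermediate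
20 | (2S,3R)-4-(2,5-dimethoxy-4-methylphenyl)-2-{(1R,3S,5R)-3-[(1E)-2,6-dimethylhepta-1,5-dien-1-yl]-5-methyl-2,8-dioxabicyclo[3.2.1]octan-1-yl}-2,3-dihydroxybutyl acetate | CC(=O)OC[C@](O)([C@@H](Cc1cc(OC)c(C)cc1OC)O)[C@]12CC[C@](C)(C[C@@H](/C=C(\C)CCC=C(C)C)O1)O2 | intermediate
21 | (2S,3R)-3-(acetyloxy)-4-(2,5-dimethoxy-4-methylphenyl)-2-{(1R,3S,5R)-3-[(1E)-2,6-dimethylhepta-1,5-dien-1-yl]-5-methyl-2,8-dioxabicyclo[3.2.1]octan-1-yl}-2-hydroxybutyl acetate | CC(=O)OC[C@](O)([C@@H](Cc1cc(OC)c(C)cc1OC)OC(C)=O)[C@]12CC[C@](C)(C[C@@H](/C=C(\C)CCC=C(C)C)O1)O2 | intermediate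
22 | (2S,3R)-3-(acetyloxy)-2-{(1R,3S,5R)-3-[(1E)-2,6-dimethylhepta-1,5-dien-1-yl]-5-methyl-2,8-dioxabicyclo[3.2.1]octan-1-yl}-2-hydroxy-4-(4-methyl-3,6-dioxocyclohexa-1,4-dien-1-yl)butyl acetate (not isolated) | CC(=O)OC[C@](O)([C@@H](CC1=CC(=O)C(C)=CC1=O)OC(C)=O)[C@]12CC[C@](C)(C[C@@H](/C=C(\C)CCC=C(C)C)O1)O2 | intermediate
23 | CNP0160303.2, (2S,3R)-3-(acetyloxy)-4-(2,5-dihydroxy-4-methylphenyl)-2-{(1R,3S,5R)-3-[(1E)-2,6-dimethylhepta-1,5-dien-1-yl]-5-methyl-2,8-dioxabicyclo[3.2.1]octan-1-yl}-2-hydroxybutyl acetate | CC(=O)OC[C@](O)([C@@H](Cc1cc(O)c(C)cc1O)OC(C)=O)[C@]12CC[C@](C)(C[C@@H](/C=C(\C)CCC=C(C)C)O1)O2 | target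

Total step count: 15 steps.
Longest linear sequence: 12 steps (steps 1–4 and 8–15, from 2,5-dimethoxy-4-methylbenzaldehyde); the geranial branch is 11 steps.

Steps most likely to fail

Step 10. Alkylidene exchange at the allyl group may be outrun by direct ethylidenation or reduction of the conjugated ester carbonyl, and closure of the seven-membered ring onto the hindered ester may be slow. Fallback: the same C4=C5 bond is made in two known stages. From 15, methylenation of the ester carbonyl with the Tebbe reagent Cp2Ti(μ-CH2)(μ-Cl)AlMe2 (pyridine, THF, −40 → 0 °C) should give the acyclic methylene enol ether F1. Ring-closing olefin metathesis of F1 between the enol ether methylene and the allyl group with the second-generation Grubbs catalyst (toluene, 70 °C) would expel ethylene and return to 16.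

Step 2. The amine catalyst may mainly promote self-aldolisation of the enolisable arylacetaldehyde, the alkoxide may be diverted to a dioxanone with a second aldehyde, or facial selectivity may be poor. Fallback: C2 is set by ketone hydrogenation instead, as follows.
- From 3, SnCl2-catalysed Roskamp homologation with methyl diazoacetate (CH2Cl2, 23 °C) would give the β-keto ester methyl 4-(2,5-dimethoxy-4-methylphenyl)-3-oxobutanoate F2.
- Noyori hydrogenation with RuCl2[(R)-BINAP] (H2, MeOH) would give the (R)-β-hydroxy ester F3.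
- Dianion formation with LiN(iPr)2 and Mannich reaction with Eschenmoser's salt (THF, −78 → −20 °C) would give the anti α-(dimethylaminomethyl) ester F4.
- Quaternisation with MeI and elimination with DBU would give the methyl (3R)-3-hydroxy-2-methylidene ester F5.
- Silylation (TBSOTf, 2,6-lutidine) would give the silyl ether methyl ester F6, and saponification (LiOH, THF/MeOH/H2O) would return to acid 7.

Step 7. Chelation may be too weak in the aqueous medium, so that both faces of the ketone are attacked and the 1,3-anti diol is not formed selectively. Fallback: the allyl group is delivered intramolecularly from a boron atom bound to the C9 oxygen. From 11, exchange with allylB(OiPr)2 and Et3N (CH2Cl2, 23 °C) would give the mixed C9 allylboronate F7. Its allyl group would be transferred to the ketone through a bicyclic chair–chair transition state with the dienyl group equatorial, to give the cyclic isopropyl borate F8 of the anti diol. Hydrolysis with aqueous NaOH would return to 13.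

Further compounds
F1 | step 10 | (4R,6S,7E)-6-({(4R)-4-[(tert-butyldimethylsilyl)oxy]-5-(2,5-dimethoxy-4-methylphenyl)-3-methylidenepent-1-en-2-yl}oxy)-4,8,12-trimethyl-4-[(triethylsilyl)oxy]trideca-1,7,11-triene (acyclic methylene enol ether) | C=C([C@@H](Cc1cc(OC)c(C)cc1OC)O[Si](C)(C)C(C)(C)C)C(=C)O[C@@H](C[C@@](C)(CC=C)O[Si](CC)(CC)CC)/C=C(\C)CCC=C(C)C
F2 | step 2 | methyl 4-(2,5-dimethoxy-4-methylphenyl)-3-oxobutanoate | COC(=O)CC(=O)Cc1cc(OC)c(C)cc1OC
F3 | step 2 | methyl (3R)-4-(2,5-dimethoxy-4-methylphenyl)-3-hydroxybutanoate | COC(=O)C[C@H](O)Cc1cc(OC)c(C)cc1OC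
F4 | step 2 | methyl (2R,3R)-4-(2,5-dimethoxy-4-methylphenyl)-2-[(dimethylamino)methyl]-3-hydroxybutanoate | COC(=O)[C@H](CN(C)C)[C@H](O)Cc1cc(OC)c(C)cc1OC
F5 | step 2 | methyl (3R)-4-(2,5-dimethoxy-4-methylphenyl)-3-hydroxy-2-methylidenebutanoate | C=C([C@@H](Cc1cc(OC)c(C)cc1OC)O)C(=O)OC
F6 | step 2 | methyl (3R)-3-[(tert-butyldimethylsilyl)oxy]-4-(2,5-dimethoxy-4-methylphenyl)-2-methylidenebutanoate | C=C([C@@H](Cc1cc(OC)c(C)cc1OC)O[Si](C)(C)C(C)(C)C)C(=O)OC
F7 | step 7 | isopropyl (4S,5E)-6,10-dimethyl-2-oxoundeca-5,9-dien-4-yl allylboronate | CC(=O)C[C@H](OB(CC=C)OC(C)C)/C=C(\C)CCC=C(C)C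
F8 | step 7 | (4R,6S)-4-allyl-6-[(1E)-2,6-dimethylhepta-1,5-dien-1-yl]-2-isopropoxy-4-methyl-1,3,2-dioxaborinane | C=CC[C@]1(C)C[C@@H](/C=C(\C)CCC=C(C)C)OB(OC(C)C)O1
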